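**Retrosynthetic overview**
- The target comes from its 6-O-TIPS ether by desilylation. The oxygenated naphthalene ring (bonds C2'–C3' and C1'–C8a') is built last, directly on the isoquinoline, by a photoredox radical [4+2] benzannulation of a 5-(prop-1-ynyl)isoquinoline with the phenacyl radical from 2-chloro-1-(2-methoxyphenyl)ethanone. The hindered biaryl axis therefore starts as an unhindered aryl–alkyne bond and no aryl–aryl coupling is needed.
- The 5-propynyl isoquinoline comes from Sonogashira coupling with propyne, after C5 iodination of the 6-silyloxy-8-methoxyisoquinoline.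
- The pyridine ring comes from a Cp*Co(III) C–H/N–O annulation of an aryl methyl ketoxime with propargyl alcohol, which installs 1-Me and 3-CH2OH together. The ketone comes from resorcinol and acetic acid, then 4-O-TIPS / 2-O-Me.
- The α-chloroketone comes from ortho-lithiated anisole and ClCH2C(O)N(OMe)Me.
- Ring order: resorcinol benzene ring (bought), then the pyridine ring, then the second naphthalene ring; the anisole ring is bought.

Assumption: the SMILES has no stereocentres and no descriptor for the 5,1' biaryl axis, so the route targets the constitution as drawn; the axis forms without control (racemic atropisomers, separable by chiral HPLC if one is wanted).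

**Step 1**
Reactants: 1 resorcinol; 2 acetic acid
Product: 3, 1-(2,4-dihydroxyphenyl)ethan-1-one
Conditions: ZnCl2 (1.2 equiv), neat AcOH, 145 °C
Reagents that add atoms: none (both partners are numbered reactants)
Why: Nencki (ZnCl2-mediated Friedel–Crafts) C-acylation of resorcinol goes to C4, which is ortho/para to both hydroxyls and less hindered than C2.

**Step 2**
Reactants: 3, 1-(2,4-dihydroxyphenyl)ethan-1-one
Product: 4, 1-{2-methoxy-4-[(triisopropylsilyl)oxy]phenyl}ethan-1-one
Conditions: TIPSCl (1.05 equiv), imidazole, DMF, 0 °C → rt; then K2CO3, MeI (excess), rt → 40 °C (one pot)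
Reagents that add atoms: triisopropylsilyl chloride, CC(C)[Si](Cl)(C(C)C)C(C)C; iodomethane, CI
Why: the free, more acidic 4-OH is silylated selectively by the bulky chloride while the 2-OH is hydrogen-bonded to the ketone, and that 2-OH is then methylated by Williamson etherification, with the bulky aryl TIPS ether stable to carbonate.

**Step 3**
Reactants: 4, 1-{2-methoxy-4-[(triisopropylsilyl)oxy]phenyl}ethan-1-one
Product: 5, (E)-1-{2-methoxy-4-[(triisopropylsilyl)oxy]phenyl}ethan-1-one oxime (OH anti to the aryl ring)
Conditions: NH2OH·HCl, NaOAc, EtOH/H2O, 70 °C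
Reagents that add atoms: hydroxylamine (as hydrochloride), NO
Why: ketone–hydroxylamine condensation gives the thermodynamically preferred E-oxime, whose nitrogen lone pair points at the aryl ring as needed for the next step.

**Step 4**
Reactants: 5, the (E)-oxime; 6 prop-2-yn-1-ol
Product: 7, {8-methoxy-1-methyl-6-[(triisopropylsilyl)oxy]isoquinolin-3-yl}methanol
Conditions: Cp*Co(CO)I2 (10 mol %), NaOAc (20 mol %), CF3CH2OH, 80 °C
Reagents that add atoms: none
Why: Cp*Co(III)-catalysed oxime-directed C–H activation / alkyne insertion / C–N formation with N–O cleavage (redox-neutral dehydrative [4+2] annulation); only one ortho C–H is available, and a terminal alkyne inserts with its substituted carbon next to N, giving the 3-CH2OH, 4-H isoquinoline.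

**Step 5**
Reactants: 7, {8-methoxy-1-methyl-6-[(triisopropylsilyl)oxy]isoquinolin-3-yl}methanol
Product: 8, {5-iodo-8-methoxy-1-methyl-6-[(triisopropylsilyl)oxy]isoquinolin-3-yl}methanol
Conditions: NIS (1.05 equiv), TFA (2 equiv), MeCN, 0 °C → rt
Reagents that add atoms: N-iodosuccinimide, O=C1CCC(=O)N1I
Why: electrophilic aromatic iodination goes to C5, the α-position para to 8-OMe and ortho to 6-OSi, whereas C7 is a β-position flanked by two oxygen substituents and the protonated pyridine ring is deactivated.

**Step 6**
Reactants: 8, the 5-iodoisoquinoline; 9 propyne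
Product: 10, {8-methoxy-1-methyl-5-(prop-1-yn-1-yl)-6-[(triisopropylsilyl)oxy]isoquinolin-3-yl}methanol
Conditions: PdCl2(PPh3)2 (5 mol %), CuI (10 mol %), propyne (1 M in THF, excess), Et3N, sealed tube, 50 °C
Reagents that add atoms: none
Why: Sonogashira coupling of an aryl iodide tolerates the ortho substituent and the free primary alcohol, and the silyl ether blocks cyclisation of the ortho-oxygen onto the alkyne (benzofuran formation).

**Step 7**
Reactants: 11 anisole; 12 2-chloro-N-methoxy-N-methylacetamide
Product: 13, 2-chloro-1-(2-methoxyphenyl)ethan-1-one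
Conditions: n-BuLi, TMEDA, Et2O, 0 °C → rt; then 12, THF, −78 → 0 °C; aq NH4Cl
Reagents that add atoms: none
Why: directed ortho-metalation of anisole followed by Weinreb amide acylation, where the chelated tetrahedral intermediate prevents over-addition and the C–Cl bond is untouched at low temperature.

**Step 8 (key step)**
Reactants: 10, the 5-(prop-1-ynyl)isoquinoline; 13, 2-chloro-1-(2-methoxyphenyl)ethan-1-one (2.5 equiv, added in portions)
Product: 14, 4-{3-(hydroxymethyl)-8-methoxy-1-methyl-6-[(triisopropylsilyl)oxy]isoquinolin-5-yl}-8-methoxy-3-methylnaphthalen-1-ol (racemic about the new biaryl axis)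
Conditions: fac-Ir(ppy)3 (2 mol %), NaHCO3, degassed DMF, blue LEDs, rt
Reagents that add atoms: none
Why: Proposed new method: excited fac-Ir(ppy)3 reduces the α-chloroketone to an electrophilic phenacyl radical, which adds to the methyl-bearing alkyne carbon of 10 (less hindered, giving the α-aryl vinyl radical); this vinyl radical closes onto the free ortho carbon of the 2-methoxybenzoyl ring (forming C1'–C8a'), Ir(IV) oxidises the cyclohexadienyl radical, and proton loss with keto–enol tautomerisation gives the 1-naphthol with OMe peri to OH; the closest known reaction is the photoredox (or Mn(OAc)3) radical [4+2] benzannulation of 2-bromo-1,3-dicarbonyl aryl ketones with alkynes to 1-naphthols, extended here to a simple α-haloketone and a hindered heteroaryl alkyne; the TIPS ether offers no easily abstractable 1,5-hydrogen, and the chloride plus the 1,3-disubstituted nitrogen suppress N-phenacylation; no stereocentre is formed.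

**Step 9**
Reactants: 14, the 6-O-TIPS biaryl
Product: 15, 5-(4-hydroxy-5-methoxy-2-methylnaphthalen-1-yl)-3-(hydroxymethyl)-8-methoxy-1-methylisoquinolin-6-ol (6-O-desmethylancistrobenomine A)
Conditions: TBAF (1.1 equiv), THF, 0 °C; AcOH quench, under N2
Reagents that add atoms: none
Why: fluoride cleaves the aryl Si–O bond selectively, leaving the methyl ethers, carbinol, naphthol and biaryl axis untouched; this is done after work-up of step 8 so that no excess chloroketone is present to alkylate the phenoxide.

**Compound list**
1 | resorcinol | Oc1cccc(O)c1 | starting material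
2 | acetic acid | CC(=O)O | starting material
3 | 1-(2,4-dihydroxyphenyl)ethan-1-one | CC(=O)c1ccc(O)cc1O | intermediate
4 | 1-{2-methoxy-4-[(triisopropylsilyl)oxy]phenyl}ethan-1-one | CC(=O)c1ccc(O[Si](C(C)C)(C(C)C)C(C)C)cc1OC | intermediate
5 | (E)-1-{2-methoxy-4-[(triisopropylsilyl)oxy]phenyl}ethan-1-one oxime | C/C(=N\O)c1ccc(O[Si](C(C)C)(C(C)C)C(C)C)cc1OC | intermediate
6 | prop-2-yn-1-ol | C#CCO | starting material
7 | {8-methoxy-1-methyl-6-[(triisopropylsilyl)oxy]isoquinolin-3-yl}methanol | Cc1nc(CO)cc2cc(O[Si](C(C)C)(C(C)C)C(C)C)cc(OC)c12 | intermediate
8 | {5-iodo-8-methoxy-1-methyl-6-[(triisopropylsilyl)oxy]isoquinolin-3-yl}methanol | Cc1nc(CO)cc2c(I)c(O[Si](C(C)C)(C(C)C)C(C)C)cc(OC)c12 | intermediate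
9 | propyne | CC#C | starting material
10 | {8-methoxy-1-methyl-5-(prop-1-yn-1-yl)-6-[(triisopropylsilyl)oxy]isoquinolin-3-yl}methanol | CC#Cc1c(O[Si](C(C)C)(C(C)C)C(C)C)cc(OC)c2c(C)nc(CO)cc12 | intermediate
11 | anisole | COc1ccccc1 | starting material
12 | 2-chloro-N-methoxy-N-methylacetamide | CON(C)C(=O)CCl | starting material
13 | 2-chloro-1-(2-methoxyphenyl)ethan-1-one | COc1ccccc1C(=O)CCl | intermediate
14 | 4-{3-(hydroxymethyl)-8-methoxy-1-methyl-6-[(triisopropylsilyl)oxy]isoquinolin-5-yl}-8-methoxy-3-methylnaphthalen-1-ol | COc1cccc2c(-c3c(O[Si](C(C)C)(C(C)C)C(C)C)cc(OC)c4c(C)nc(CO)cc34)c(C)cc(O)c12 | intermediate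
15 | 5-(4-hydroxy-5-methoxy-2-methylnaphthalen-1-yl)-3-(hydroxymethyl)-8-methoxy-1-methylisoquinolin-6-ol | COc1cccc2c(-c3c(O)cc(OC)c4c(C)nc(CO)cc34)c(C)cc(O)c12 | target

**Totals**
Total steps: 9. Longest linear sequence: 8 (steps 1–6, 8, 9); step 7 is the convergent branch.

**Three steps most likely to fail, with fallbacks**
1. Step 8 (radical benzannulation). The phenacyl radical may add too slowly to the hindered alkyne, or be reduced or dimerise instead. Fallback: switch to the doubly activated precursor ethyl 2-bromo-3-(2-methoxyphenyl)-3-oxopropanoate, the substrate class for which this benzannulation is established, then remove the extra C3' ester by saponification and thermal decarboxylation of the 1-hydroxy-2-naphthoic acid (two more steps).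
2. Step 4 (Co(III) annulation with free propargyl alcohol). Risks are β-hydroxide elimination to an allene, low reactivity of the ortho-methoxy oxime, and regiochemical leakage. Fallback: build the ring in stages by Rh(III)-catalysed oxime-directed ortho-C–H olefination with methyl acrylate, 6π-aza-electrocyclisation with loss of water to the isoquinoline-3-carboxylate, then DIBAL-H reduction to the carbinol.
3. Step 5 (C5 iodination). Risks are competing C7 or C4 attack and sluggish reaction of the protonated heterocycle next to the bulky silyl ether. Fallback: remove the silyl group first, iodinate the free 6-isoquinolinol under phenoxide control (I2, morpholine; 2-naphthol-type α-selectivity), and re-silylate before the Sonogashira coupling.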